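**Retrosynthetic overview**

- The 13E allylic acetate comes from the 8,15-diol, the diol from a terminal alkyne by zirconium-catalysed methylalumination and formaldehyde capture, and the alkyne from a C13 methyl ester that is carried inert through the core-forming steps.
- H-5 is cis to the C8 hydroxyl across ring B. This is the retron for a hydroxyl-directed hydrogenation of a C5=C6 alkene, so C5 is set last on the core.
- Key disconnection: ring B is read as an acyclic tetrasubstituted 2-en-one C10=C9–C8(=O)CH3 (C8 carbinol = ketone carbon, quaternary C10 = β-carbon) joined to a C5–C6–C7 allylsilane that acts as a propane-1,3-diyl dinucleophile. One acid-catalysed operation forms C5–C10 (ring A, first) and then C7–C8 (ring B, second).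
- The acyclic, achiral precursor is assembled by B-alkyl Suzuki coupling of an allylsilane diene (from 2,2-dimethylpent-4-enal) with the enol triflate of methyl 4-acetyl-5-oxohexanoate (from acetylacetone and methyl acrylate).

Key step: step 6

Remark: the SMILES is read as (5R,8S,9R,10S) in labdane numbering, a cis-fused decalin with H-5, the 8-hydroxyl, the C9 side chain and the C10 methyl on one face; which antipode of the chiral acid in step 6 gives this series must be found by experiment, and the drawings assume the matching antipode.

**Route**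

Step 1
Reactants: 1 methyltriphenylphosphonium bromide; 2 (iodomethyl)trimethylsilane
Product: 4 [2-(trimethylsilyl)ethyl]triphenylphosphonium iodide, via methylenetriphenylphosphorane 3 (not isolated)
Conditions: n-BuLi (1.0 equiv), THF, 0 °C; then 2, 0 °C → rt
Reagents that add atoms: none
Why: Deprotonation gives the non-stabilised ylide 3, which should be C-alkylated by the primary iodide (SN2 alkylation of a phosphorus ylide); no stereocentre is formed.

Step 2
Reactants: 4 [2-(trimethylsilyl)ethyl]triphenylphosphonium iodide; 5 2,2-dimethylpent-4-enal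
Product: 7 (Z)-(4,4-dimethylhepta-2,6-dien-1-yl)trimethylsilane, via silyl ylide 6 (not isolated)
Conditions: n-BuLi, THF, −78 → 0 °C; then 5, −78 °C → rt
Reagents that add atoms: none
Why: Wittig olefination of the α-quaternary aldehyde with the non-stabilised β-silyl ylide should give the allylsilane with the Z geometry usual for such ylides; the terminal alkene is untouched.

Step 3
Reactants: 8 acetylacetone; 9 methyl acrylate
Product: 10 methyl 4-acetyl-5-oxohexanoate
Conditions: K2CO3 (10 mol %), acetone, rt (8 in twofold excess)
Reagents that add atoms: none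
Why: Base-catalysed Michael addition of the 1,3-diketone to the acrylate; the excess of diketone should suppress double addition, and no stereocentre is formed.

Step 4
Reactants: 10 methyl 4-acetyl-5-oxohexanoate
Product: 12 methyl (4Z)-4-acetyl-5-(trifluoromethylsulfonyloxy)hex-4-enoate, via sodium enolate 11 (not isolated)
Conditions: NaH, THF, 0 °C; Tf2O, −78 → 0 °C
Reagents that add atoms: trifluoromethanesulfonic anhydride, O=S(=O)(OS(=O)(=O)C(F)(F)F)C(F)(F)F
Why: O-sulfonylation of the chelated, U-shaped sodium enolate should place the triflate cis to the remaining acetyl group (Z), which fixes the geometry of the later tetrasubstituted enone.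

Step 5
Reactants: 7 (Z)-(4,4-dimethylhepta-2,6-dien-1-yl)trimethylsilane; 12 methyl (4Z)-4-acetyl-5-(trifluoromethylsulfonyloxy)hex-4-enoate
Product: 14 methyl (4Z,10Z)-4-acetyl-5,9,9-trimethyl-12-(trimethylsilyl)dodeca-4,10-dienoate, via alkylborane 13 (not isolated)
Conditions: 9-BBN-H, THF, 0 °C → rt; then 12, PdCl2(dppf) (5 mol %), AsPh3 (10 mol %), Cs2CO3, DMF–H2O, rt
Reagents that add atoms: none
Why: 9-BBN should hydroborate only the monosubstituted alkene (the Z-disubstituted allylsilane alkene next to the quaternary carbon is far slower), and B-alkyl Suzuki–Miyaura coupling with the activated enol triflate proceeds with retention of alkene geometry.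

Step 6
Reactants: 14 methyl (4Z,10Z)-4-acetyl-5,9,9-trimethyl-12-(trimethylsilyl)dodeca-4,10-dienoate
Product: 18 methyl (8S,9R,10R)-8-hydroxy-14,15,16-trinorlabd-5-en-13-oate, via silyl enol ether 15 (not isolated), via keto olefin 16 (not isolated), via silyl ether 17 (not isolated)
Conditions: enantiopure imidodiphosphorimidate Brønsted acid (IDPi built from two 3,3′-bis[3,5-bis(trifluoromethyl)phenyl]-BINOL units, both P=N–SO2CF3; 5 mol %), CH2Cl2, 4 Å MS, −78 → −20 °C; then K2CO3, MeOH, 0 °C
Reagents that add atoms: none
Why: Proposed new method: the acid is silylated by the first turnovers, and the resulting Me3Si+/chiral-anion pair activates the enone so that the allylsilane γ-carbon C5 adds to the β-carbon C10 with anti-SE2′ loss of silicon (6-exo-trig Hosomi–Sakurai closure of ring A) to give silyl enol ether 15; the proton form of the same catalyst then protonates C9 to give the O-activated methyl ketone 16, whose vinyl group attacks C8 through C7 (6-endo Prins-type carbonyl–ene closure of ring B), and the C6 cation loses H-5 to leave the C5=C6 alkene and silyl ether 17, so that 14 → 17 is a catalytic isomerisation in which silicon travels from C7 to O8 and a proton from C5 to C9. The closest known reactions are silylium- and triflimide-catalysed conjugate Hosomi–Sakurai allylation of enones, enantioselective silylium catalysis with imidodiphosphorimidate anions (allylation of aldehydes, Mukaiyama–Michael additions), and Lewis- or Brønsted-acid-promoted intramolecular carbonyl–ene (Prins) cyclisation of olefinic carbonyl compounds; their fusion in one flask and face control at a tetrasubstituted enone are untested. C10 should be set by the chiral counter-anion, which shields one face of the planar silyloxyallyl cation. C9 and C8 should be set in the chair transition state of ring-B closure under Curtin–Hammett conditions (reversible C9 protonation of 15): the propanoate arm is equatorial and so cis to the C10 methyl, and the ketone methyl is equatorial to avoid a 1,3-diaxial clash with the C10 methyl, so the oxygen is axial and cis to the C10 methyl. C5 is deliberately erased, so the diastereoselectivity of the first ring closure does not matter. The step needs 1,4- over 1,2-attack of the allylsilane (six- against eight-membered ring), attack of the terminal vinyl carbon, and proton loss towards C5, which is the normal ene outcome (homoallylic rather than allylic alcohol) and the more substituted alkene.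

Step 7
Reactants: 18 methyl (8S,9R,10R)-8-hydroxy-14,15,16-trinorlabd-5-en-13-oate
Product: 19 methyl (5R,8S,9R,10S)-8-hydroxy-14,15,16-trinorlabdan-13-oate
Conditions: [Ir(cod)(PCy3)(py)]PF6 (10 mol %), H2 (1–20 bar), CH2Cl2, rt
Reagents that add atoms: none
Why: Hydroxyl-directed homogeneous hydrogenation (Crabtree type, as for cyclohex-3-enols): the axial C8 hydroxyl binds iridium and should deliver hydrogen to its own face of the C5=C6 alkene, setting H-5 cis to the hydroxyl and the C10 methyl (cis ring fusion, 5R).

Step 8
Reactants: 19 methyl (5R,8S,9R,10S)-8-hydroxy-14,15,16-trinorlabdan-13-oate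
Product: 20 (5R,8S,9R,10S)-8,13-epoxy-14,15,16-trinorlabdan-13-ol (lactol, anomer mixture, in equilibrium with the 8-hydroxy-13-aldehyde)
Conditions: i-Bu2AlH (3 equiv), CH2Cl2, −78 °C; aq. potassium sodium tartrate
Reagents that add atoms: none
Why: Partial ester reduction at low temperature; the aldehyde released on work-up should be trapped by the neighbouring tertiary hydroxyl as the six-membered lactol, and no core stereocentre is touched.

Step 9
Reactants: 20 (5R,8S,9R,10S)-8,13-epoxy-14,15,16-trinorlabdan-13-ol
Product: 21 (5R,8S,9R,10S)-15,16-dinorlabd-13-yn-8-ol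
Conditions: MeC(O)C(N2)P(O)(OMe)2, K2CO3, MeOH, 0 °C → rt
Reagents that add atoms: dimethyl (1-diazo-2-oxopropyl)phosphonate, COP(=O)(OC)C(=[N+]=[N-])C(C)=O
Why: Seyferth–Gilbert homologation with the Ohira–Bestmann reagent acts on the open hydroxy-aldehyde form of the lactol and should give the terminal alkyne under mild base that leaves the tertiary alcohol alone.

Step 10
Reactants: 21 (5R,8S,9R,10S)-15,16-dinorlabd-13-yn-8-ol
Product: 23 (5R,8S,9R,10S)-labd-13E-ene-8,15-diol, via alkenylalane 22 (not isolated)
Conditions: AlMe3 (4 equiv), Cp2ZrCl2 (0.3 equiv), CH2Cl2, 0 °C → rt; then n-BuLi, THF, −78 °C; (CH2O)n, −78 °C → rt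
Reagents that add atoms: trimethylaluminium, C[Al](C)C; formaldehyde (as paraformaldehyde), C=O
Why: Negishi zirconium-catalysed carboalumination adds methyl and aluminium syn across the alkyne with methyl on the internal carbon (the tertiary alcohol is masked in the flask as its aluminium alkoxide), and the alkenylalanate adds to formaldehyde with retention, which should fix the 13E geometry.

Step 11
Reactants: 23 (5R,8S,9R,10S)-labd-13E-ene-8,15-diol
Product: 24 (5R,8S,9R,10S)-8-hydroxylabd-13E-en-15-yl acetate (target)
Conditions: Ac2O (1.2 equiv), pyridine, DMAP (5 mol %), CH2Cl2, 0 °C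
Reagents that add atoms: acetic anhydride, CC(=O)OC(C)=O
Why: Chemoselective acylation: the primary allylic alcohol should be acetylated while the hindered tertiary alcohol stays free.

**Compound list**

1 | methyltriphenylphosphonium bromide | C[P+](c1ccccc1)(c1ccccc1)c1ccccc1.[Br-] | starting material
2 | (iodomethyl)trimethylsilane | C[Si](C)(C)CI | starting material
3 | methylenetriphenylphosphorane | C=P(c1ccccc1)(c1ccccc1)c1ccccc1 | intermediate
4 | [2-(trimethylsilyl)ethyl]triphenylphosphonium iodide | C[Si](C)(C)CC[P+](c1ccccc1)(c1ccccc1)c1ccccc1.[I-] | intermediate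
5 | 2,2-dimethylpent-4-enal | CC(C)(CC=C)C=O | starting material
6 | [2-(trimethylsilyl)ethylidene]triphenylphosphorane | C[Si](C)(C)CC=P(c1ccccc1)(c1ccccc1)c1ccccc1 | intermediate
7 | (Z)-(4,4-dimethylhepta-2,6-dien-1-yl)trimethylsilane | C[Si](C)(C)C/C=C\C(C)(C)CC=C | intermediate
8 | acetylacetone (pentane-2,4-dione) | CC(=O)CC(C)=O | starting material
9 | methyl acrylate | C=CC(=O)OC | starting material
10 | methyl 4-acetyl-5-oxohexanoate | COC(=O)CCC(C(C)=O)C(C)=O | intermediate
11 | sodium (Z)-enolate of 10 (chelated) | COC(=O)CC/C(C(C)=O)=C(\C)[O-].[Na+] | intermediate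
12 | methyl (4Z)-4-acetyl-5-(trifluoromethylsulfonyloxy)hex-4-enoate | COC(=O)CC/C(C(C)=O)=C(\C)OS(=O)(=O)C(F)(F)F | intermediate
13 | 9-[(5Z)-4,4-dimethyl-7-(trimethylsilyl)hept-5-en-1-yl]-9-borabicyclo[3.3.1]nonane | C[Si](C)(C)C/C=C\C(C)(C)CCCB1C2CCCC1CCC2 | intermediate
14 | methyl (4Z,10Z)-4-acetyl-5,9,9-trimethyl-12-(trimethylsilyl)dodeca-4,10-dienoate | COC(=O)CC/C(C(C)=O)=C(\C)CCCC(C)(C)/C=C\C[Si](C)(C)C | intermediate
15 | methyl 4-[(1S,2S)-2-ethenyl-1,3,3-trimethylcyclohexyl]-5-(trimethylsilyloxy)hex-4-enoate (vinyl and side arm trans; enol ether geometry not defined) | COC(=O)CCC(=C(C)O[Si](C)(C)C)[C@@]1(C)CCCC(C)(C)[C@@H]1C=C | intermediate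
16 | methyl (4R)-4-[(1S,2S)-2-ethenyl-1,3,3-trimethylcyclohexyl]-5-oxohexanoate | COC(=O)CC[C@@H](C(C)=O)[C@@]1(C)CCCC(C)(C)[C@@H]1C=C | intermediate
17 | methyl (8S,9R,10R)-8-(trimethylsilyloxy)-14,15,16-trinorlabd-5-en-13-oate | COC(=O)CC[C@@H]1[C@@]2(C)CCCC(C)(C)C2=CC[C@]1(C)O[Si](C)(C)C | intermediate
18 | methyl (8S,9R,10R)-8-hydroxy-14,15,16-trinorlabd-5-en-13-oate | COC(=O)CC[C@@H]1[C@@]2(C)CCCC(C)(C)C2=CC[C@]1(C)O | intermediate
19 | methyl (5R,8S,9R,10S)-8-hydroxy-14,15,16-trinorlabdan-13-oate (cis-fused) | COC(=O)CC[C@@H]1[C@@]2(C)CCCC(C)(C)[C@H]2CC[C@]1(C)O | intermediate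
20 | (5R,8S,9R,10S)-8,13-epoxy-14,15,16-trinorlabdan-13-ol (lactol, anomer mixture) | OC1CC[C@@H]2[C@@]3(C)CCCC(C)(C)[C@H]3CC[C@]2(C)O1 | intermediate
21 | (5R,8S,9R,10S)-15,16-dinorlabd-13-yn-8-ol | C#CCC[C@@H]1[C@@]2(C)CCCC(C)(C)[C@H]2CC[C@]1(C)O | intermediate
22 | (13E)-alkenyldimethylalane of 21, O8 as dimethylaluminium alkoxide | C[Al](C)/C=C(\C)CC[C@@H]1[C@@]2(C)CCCC(C)(C)[C@H]2CC[C@]1(C)O[Al](C)C | intermediate
23 | (5R,8S,9R,10S)-labd-13E-ene-8,15-diol | OC/C=C(\C)CC[C@@H]1[C@@]2(C)CCCC(C)(C)[C@H]2CC[C@]1(C)O | intermediate
24 | (5R,8S,9R,10S)-8-hydroxylabd-13E-en-15-yl acetate | CC(=O)OC/C=C(\C)CC[C@@H]1[C@@]2(C)CCCC(C)(C)[C@H]2CC[C@]1(C)O | target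

**Step count and risks**

Total step count: 11. Longest linear sequence: 9 steps (steps 1, 2, 5, 6, 7, 8, 9, 10, 11; the branch through steps 3 and 4 is equally long).

Steps most likely to fail:

1. Step 6 (Proposed new method). The second ring closure may not follow the conjugate allylation in the same flask. The secondary C6 cation may also undergo hydride and methyl shifts instead of clean proton loss towards C5. Face selection at the tetrasubstituted enone may be poor. Fallback, setting out from 14 and returning at 18: the two bond formations are run apart with established reagents and the material is resolved. TiCl4 in CH2Cl2 at −78 °C effects the intramolecular Hosomi–Sakurai conjugate addition and gives, after aqueous work-up, the racemic keto olefin F1. Me2AlCl in CH2Cl2 (−78 → 0 °C) then effects the Lewis-acid carbonyl–ene cyclisation to the racemic homoallylic alcohol F2. Saponification (LiOH, THF–H2O) gives the racemic hydroxy acid F3. This is resolved by crystallisation of its salt with (S)-1-phenylethylamine (or the antipode, whichever gives the less soluble salt of the wanted acid), the salt F4. Cold dilute acid liberates the enantiopure hydroxy acid F5, and Me3SiCHN2 in MeOH–toluene returns the methyl ester 18.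

2. Step 7. The cationic iridium catalyst may fail to reach the trisubstituted alkene between two quaternary carbons, or hydrogen may add from the face opposite to the hydroxyl and give the trans-fused epimer. Fallback, setting out from 18 and returning at 19: hydrogen is delivered through a silicon tether instead. The tertiary alcohol is silylated with (HMe2Si)2NH to the hydridosilyl ether F6. Intramolecular hydrosilylation with Pt2[(CH2=CHSiMe2)2O]3 adds Si–H syn from the hydroxyl face (silicon to C6, hydrogen to C5) and closes the oxasilolane F7. Protodesilylation (Bu4NF, DMF, 80 °C) then removes silicon to give 19.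

3. Step 5. The vinylogous acyl triflate may be hydrolysed or reduced faster than it undergoes transmetallation with the hindered alkylborane, and the enone may lose its geometry under the basic conditions. Fallback, setting out from 7 and 10 and returning at 14: the bond is made by cuprate addition–elimination. The alkylborane 13 from 7 is iodinated in the flask (I2, NaOMe) to the primary iodide F8. Diketone 10 is converted with NaH and ClP(O)(OEt)2 into the (Z)-enol phosphate F9. Iodine–lithium exchange on the iodide (t-BuLi, Et2O, −78 °C) and CuI give the lithium dialkylcuprate F10, which should displace the phosphate with retention of geometry at −78 °C to give 14.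

**Further compounds**

F1 | step 6 | methyl 4-(2-ethenyl-1,3,3-trimethylcyclohexyl)-5-oxohexanoate (racemic, diastereomer mixture) | COC(=O)CCC(C(C)=O)C1(C)CCCC(C)(C)C1C=C
F2 | step 6 | racemic methyl 8-hydroxy-14,15,16-trinorlabd-5-en-13-oate (relative configuration as in 18) | COC(=O)CCC1C2(C)CCCC(C)(C)C2=CCC1(C)O
F3 | step 6 | racemic 8-hydroxy-14,15,16-trinorlabd-5-en-13-oic acid | OC(=O)CCC1C2(C)CCCC(C)(C)C2=CCC1(C)O
F4 | step 6 | (S)-1-phenylethylammonium (8S,9R,10R)-8-hydroxy-14,15,16-trinorlabd-5-en-13-oate | C[C@H]([NH3+])c1ccccc1.[O-]C(=O)CC[C@@H]1[C@@]2(C)CCCC(C)(C)C2=CC[C@]1(C)O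
F5 | step 6 | (8S,9R,10R)-8-hydroxy-14,15,16-trinorlabd-5-en-13-oic acid | OC(=O)CC[C@@H]1[C@@]2(C)CCCC(C)(C)C2=CC[C@]1(C)O
F6 | step 7 | methyl (8S,9R,10R)-8-(dimethylsilyloxy)-14,15,16-trinorlabd-5-en-13-oate | COC(=O)CC[C@@H]1[C@@]2(C)CCCC(C)(C)C2=CC[C@]1(C)O[SiH](C)C
F7 | step 7 | cis-fused oxasilolane from F6 (O8–SiMe2–C6, H-5 on the hydroxyl face) | COC(=O)CC[C@@H]1[C@@]2(C)CCCC(C)(C)[C@H]2[C@H]3C[C@]1(C)O[Si]3(C)C
F8 | step 5 | (Z)-(7-iodo-4,4-dimethylhept-2-en-1-yl)trimethylsilane | C[Si](C)(C)C/C=C\C(C)(C)CCCI
F9 | step 5 | methyl (4Z)-4-acetyl-5-(diethoxyphosphoryloxy)hex-4-enoate | COC(=O)CC/C(C(C)=O)=C(\C)OP(=O)(OCC)OCC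
F10 | step 5 | lithium bis[(5Z)-4,4-dimethyl-7-(trimethylsilyl)hept-5-en-1-yl]cuprate | [Li+].C[Si](C)(C)C/C=C\C(C)(C)CCC[Cu-]CCCC(C)(C)/C=C\C[Si](C)(C)C
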